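**Retrosynthetic overview**
- Tiglate C–O bond: the target comes from a primary allylic alcohol and tigloyl chloride.
- C(α)–CH2OH bond: the (Z)-2-(hydroxymethyl)but-2-enoate comes from a but-2-ynoate ester and formaldehyde by syn hydroalumination and trapping, which fixes the Z geometry.
- Key disconnection, the stereogenic benzylic/allylic C–O bond: the (S)-1-arylallyl but-2-ynoate comes from the racemic aryl vinyl carbinol and but-2-ynoic acid by an enantioconvergent iridium-catalysed dehydrative allylic esterification.
- The carbinol comes from 3,4,5-trimethoxybenzaldehyde and vinylmagnesium bromide.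
- No ring is formed; the only ring, the arene, is bought.

Assumption: the (S)-configured ligand is taken to give the (S)-ester in step 2; this sense of induction is not predictable for a new nucleophile and is checked by chiral HPLC on the first run, and the (R)-ligand is used if it is opposite. Compounds are numbered in the order of the forward steps.

**Step 1**
Reactants: 1 3,4,5-trimethoxybenzaldehyde; 2 vinylmagnesium bromide
Product: 4 rac-1-(3,4,5-trimethoxyphenyl)prop-2-en-1-ol, via bromomagnesium alkoxide 3 (not isolated)
Conditions: CH2=CHMgBr (1.2 equiv), THF, 0 °C, 1 h; then sat. aq NH4Cl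
Reagents that add atoms: none
Why: Grignard 1,2-addition to a non-enolisable aryl aldehyde gives the aryl vinyl carbinol cleanly; the stereocentre is made racemic on purpose because step 2 is enantioconvergent.

**Step 2**
Reactants: 4 rac-1-(3,4,5-trimethoxyphenyl)prop-2-en-1-ol; 5 but-2-ynoic acid
Product: 6 (S)-1-(3,4,5-trimethoxyphenyl)prop-2-en-1-yl but-2-ynoate
Conditions: [Ir(cod)Cl]2 (3 mol %), (S)-L (12 mol %), 5 (2.0 equiv), 3 Å molecular sieves, ClCH2CH2Cl, 25 °C, 16 h; chromatography on Et3N-deactivated silica [L = 4-(5H-dibenzo[b,f]azepin-5-yl)dinaphtho[2,1-d:1',2'-f][1,3,2]dioxaphosphepine, the BINOL-derived phosphoramidite–olefin ligand]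
Reagents that add atoms: none
Why: Proposed new method: an enantioconvergent dehydrative allylic esterification (iridium-catalysed allylic substitution with a free carboxylic acid as O-nucleophile and an unactivated racemic branched allylic alcohol as electrophile), in which the monovalent iridium/(P,olefin) complex binds the vinyl group of either enantiomer of 4, acid 5 (pKa about 2.6, serving also as Brønsted promoter) activates the hydroxyl, ionisation gives one cationic trivalent iridium η3-(1-arylallyl) complex common to both enantiomers, and the carboxylic acid oxygen attacks the aryl-bearing terminus on the face opposite the metal under ligand control, forming the stereogenic C–O bond as the branched (S)-ester while the sieves remove water; the closest known reaction types are the enantioconvergent etherification and amination of racemic aryl vinyl carbinols with this catalyst family (sulfamic acid there being both promoter and nucleophile source) and the iridium/phosphoramidite esterification of linear allylic carbonates with carboxylate salts.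

**Step 3**
Reactants: 6 (S)-1-(3,4,5-trimethoxyphenyl)prop-2-en-1-yl but-2-ynoate; 7 formaldehyde
Product: 10 (S)-1-(3,4,5-trimethoxyphenyl)prop-2-en-1-yl (Z)-2-(hydroxymethyl)but-2-enoate, via vinylalane 8 (not isolated), via aluminium alkoxide 9 (not isolated)
Conditions: iBu2AlH (1.2 equiv), NMO (1.3 equiv), THF, 0 °C, 30 min; 6, −20 → 0 °C, 1 h; CH2O gas (cracked from paraformaldehyde at 150 °C, N2 stream), −20 → 0 °C; aq potassium sodium tartrate
Reagents that add atoms: none
Why: Vinylalumination, that is conjugate syn-hydroalumination of the ynoate by the amine-oxide-complexed aluminium hydride, puts H on C3 and Al on C2 cis to each other, and aldol-type trapping by formaldehyde with retention (attack cis to the β-hydrogen) gives the Z enoate with the β-methyl cis to the ester carbonyl; the cold, non-acidic conditions leave the (S)-allylic ester centre untouched.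

**Step 4**
Reactants: 10 (S)-1-(3,4,5-trimethoxyphenyl)prop-2-en-1-yl (Z)-2-(hydroxymethyl)but-2-enoate; 11 (E)-2-methylbut-2-enoyl chloride (tigloyl chloride)
Product: 12 (S)-1-(3,4,5-trimethoxyphenyl)prop-2-en-1-yl (Z)-2-({[(E)-2-methylbut-2-enoyl]oxy}methyl)but-2-enoate
Conditions: 11 (1.5 equiv), pyridine (3 equiv), CH2Cl2, 0 °C → rt, 3 h
Reagents that add atoms: none
Why: Acylation of the unhindered primary allylic alcohol with an acid chloride and pyridine (Einhorn acylation) forms the tiglate without a strongly nucleophilic catalyst, so no SN2′ or addition–elimination path scrambles the Z enoate, and pyridine buffers HCl so the acid-sensitive (S)-1-arylallyl ester is not ionised.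

**Compound list**
1 | 3,4,5-trimethoxybenzaldehyde | COc1cc(C=O)cc(OC)c1OC | starting material
2 | vinylmagnesium bromide | C=C[Mg]Br | starting material
3 | bromomagnesium 1-(3,4,5-trimethoxyphenyl)prop-2-en-1-olate (racemic) | C=CC(O[Mg]Br)c1cc(OC)c(OC)c(OC)c1 | intermediate
4 | rac-1-(3,4,5-trimethoxyphenyl)prop-2-en-1-ol | C=CC(O)c1cc(OC)c(OC)c(OC)c1 | intermediate
5 | but-2-ynoic acid | CC#CC(=O)O | starting material
6 | (S)-1-(3,4,5-trimethoxyphenyl)prop-2-en-1-yl but-2-ynoate | C=C[C@H](OC(=O)C#CC)c1cc(OC)c(OC)c(OC)c1 | intermediate
7 | formaldehyde (monomer; bought as paraformaldehyde and cracked) | C=O | starting material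
8 | (S)-1-(3,4,5-trimethoxyphenyl)prop-2-en-1-yl (E)-2-(diisobutylalumanyl)but-2-enoate (vinylalane, NMO-coordinated, in equilibrium with its aluminium allenolate form) | C=C[C@H](OC(=O)/C(=C\C)[Al](CC(C)C)CC(C)C)c1cc(OC)c(OC)c(OC)c1 | intermediate
9 | diisobutylaluminium alkoxide of 10 | C=C[C@H](OC(=O)/C(=C\C)CO[Al](CC(C)C)CC(C)C)c1cc(OC)c(OC)c(OC)c1 | intermediate
10 | (S)-1-(3,4,5-trimethoxyphenyl)prop-2-en-1-yl (Z)-2-(hydroxymethyl)but-2-enoate | C=C[C@H](OC(=O)/C(=C\C)CO)c1cc(OC)c(OC)c(OC)c1 | intermediate
11 | (E)-2-methylbut-2-enoyl chloride (tigloyl chloride) | C/C=C(\C)C(=O)Cl | starting material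
12 | (S)-1-(3,4,5-trimethoxyphenyl)prop-2-en-1-yl (Z)-2-({[(E)-2-methylbut-2-enoyl]oxy}methyl)but-2-enoate | C=C[C@H](OC(=O)/C(=C\C)COC(=O)/C(C)=C/C)c1cc(OC)c(OC)c(OC)c1 | target

**Totals**
Total step count: 4. Longest linear sequence: 4 (1 → 4 → 6 → 10 → 12).

**Steps most likely to fail**

Step 2 (the proposed new esterification). The free acid may be too weak a nucleophile, the alkyne may bind the monovalent iridium centre, bis-allyl ether may form, or the product may re-ionise and drift to the linear cinnamyl ester. The fallback uses known chemistry, sets out from 4 and comes back at 6. Racemic 4 is resolved with immobilised Candida antarctica lipase B and vinyl acetate in MTBE at 30 °C to about 52 % conversion. The fast-reacting enantiomer is acetylated to (R)-1-(3,4,5-trimethoxyphenyl)prop-2-en-1-yl acetate F2. The unreacted (S)-1-(3,4,5-trimethoxyphenyl)prop-2-en-1-ol F1 is separated by chromatography (at most 50 % yield). F1 is then esterified with but-2-ynoic acid 5 under Steglich conditions (DCC, 5 mol % DMAP, CH2Cl2, −20 → 0 °C), which forms the acyl C–O bond with retention and gives 6.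

Step 3 (vinylalumination on the sensitive 1-arylallyl ester). Possible failures are 1,2-reduction or ionisation of the allylic ester, Claisen-type [3,3] shift of the allenolate, or partial loss of Z geometry. The fallback is convergent: the aluminium chemistry is run on a robust simple ester and the chiral alcohol is attached last. It sets out from 5 and comes back at 12.
- But-2-ynoic acid 5 is converted with tert-butyl 2,2,2-trichloroacetimidate and catalytic BF3·OEt2 in CH2Cl2/cyclohexane into tert-butyl but-2-ynoate F3.
- Treatment with iBu2AlH/NMO in THF at 0 °C gives the vinylalane tert-butyl (E)-2-(diisobutylalumanyl)but-2-enoate F4.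
- Formaldehyde gas converts it into the diisobutylaluminium alkoxide of tert-butyl (Z)-2-(hydroxymethyl)but-2-enoate F5, and tartrate work-up gives tert-butyl (Z)-2-(hydroxymethyl)but-2-enoate F6.
- Acylation with tigloyl chloride 11 and pyridine gives tert-butyl (Z)-2-({[(E)-2-methylbut-2-enoyl]oxy}methyl)but-2-enoate F7.
- CF3CO2H in CH2Cl2 at 0 °C removes the tert-butyl group to give (Z)-2-({[(E)-2-methylbut-2-enoyl]oxy}methyl)but-2-enoic acid F8.
- F8 is coupled with (S)-1-(3,4,5-trimethoxyphenyl)prop-2-en-1-ol F1, made as in the fallback to step 2, using DCC and catalytic DMAP in CH2Cl2 at 0 °C, to give 12.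

Step 4 (tigloylation). Possible failures are Z → E isomerisation of the 2-(acyloxymethyl)enoate by SN2′ chemistry, or base-induced deconjugation/isomerisation of tigloyl chloride through its vinylketene. The fallback reverses the roles of the partners, sets out from 10 and comes back at 12. Alcohol 10 is activated as the electrophile under Mitsunobu conditions (tiglic acid 1.3 equiv, PPh3, diisopropyl azodicarboxylate, THF, 0 °C), and the tiglate anion displaces the oxyphosphonium group at the primary carbon by direct SN2. No acid chloride or amine base is present.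

**Further compounds**
F1 | step 2 | (S)-1-(3,4,5-trimethoxyphenyl)prop-2-en-1-ol | C=C[C@H](O)c1cc(OC)c(OC)c(OC)c1
F2 | step 2 | (R)-1-(3,4,5-trimethoxyphenyl)prop-2-en-1-yl acetate | C=C[C@@H](OC(C)=O)c1cc(OC)c(OC)c(OC)c1
F3 | step 3 | tert-butyl but-2-ynoate | CC#CC(=O)OC(C)(C)C
F4 | step 3 | tert-butyl (E)-2-(diisobutylalumanyl)but-2-enoate | CC(C)(C)OC(=O)/C(=C\C)[Al](CC(C)C)CC(C)C
F5 | step 3 | diisobutylaluminium alkoxide of tert-butyl (Z)-2-(hydroxymethyl)but-2-enoate | CC(C)(C)OC(=O)/C(=C\C)CO[Al](CC(C)C)CC(C)C
F6 | step 3 | tert-butyl (Z)-2-(hydroxymethyl)but-2-enoate | CC(C)(C)OC(=O)/C(=C\C)CO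
F7 | step 3 | tert-butyl (Z)-2-({[(E)-2-methylbut-2-enoyl]oxy}methyl)but-2-enoate | CC(C)(C)OC(=O)/C(=C\C)COC(=O)/C(C)=C/C
F8 | step 3 | (Z)-2-({[(E)-2-methylbut-2-enoyl]oxy}methyl)but-2-enoic acid | OC(=O)/C(=C\C)COC(=O)/C(C)=C/C
F0 | step 4 | none | none
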